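5 questions stand below, and two chemists reading the same runs hang them on different rate laws.

| flask | starting material | second substrate | free enzyme | remark | time |
|---|---|---|---|---|---|
| Tuesday's | 0.20 M | 0.40 M | 40 µM | run made earlier |  |
| Friday's | 0.10 M | 0.40 M | 40 µM | run made earlier |  |
| Sunday's | 0.15 M | 0.40 M | 40 µM | run made earlier |  |
| theta | 0.20 M (fed, over 1.60 min) | 0.400 M | 40 µM | all but starting material at the start; starting material goes in evenly over 1.60 min, the run ends at 2.0 min | 2.0 min |
| epsilon | 0.20 M | 0.400 M | 40 µM | one stirred flow tank at steady state, fed with the mixture as stated, mean residence time 6.00 min |  |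
| gamma | 0.20 M | 0.400 M | 40 µM | a single well-mixed tank run continuously and read at steady state, 2.0 min in it on average |  |
| eta | 0.20 M | 0.400 M | 40 µM | everything together in a closed stirred flask, run for 2.0 min | 2.0 min |

| run | time / s | target / % |
|---|---|---|
| Tuesday's | 10.0 | 0 |
| Tuesday's | 25.0 | 2.9 |
| Tuesday's | 40.0 | 2.9 |
| Tuesday's | 60.0 | 4.8 |
| Tuesday's | 90.0 | 6.3 |
| Tuesday's | 120 | 10.0 |
| Friday's | 10.0 | 1.6 |
| Friday's | 15.0 | 1.8 |
| Friday's | 25.0 | 4.0 |
| Friday's | 40.0 | 5.6 |
| Friday's | 60.0 | 8.8 |
| Friday's | 80.0 | 11.1 |
| Sunday's | 10.0 | 0 |
| Sunday's | 15.0 | 1.3 |
| Sunday's | 25.0 | 1.8 |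
| Sunday's | 40.0 | 3.6 |
| Sunday's | 80.0 | 7.9 |

(scatter of a reading: 0.5 percentage points)

- percentages count the starting material that a species holds: one resting dimer or self-condensation product counts as two
- target is meant together with its idle adduct
- the stated concentrations are those of everything mixed, before any reaction; amounts are the same in each set-up
- candidate steps: starting material + free enzyme <-> first complex; first complex <-> loaded enzyme + first product; second substrate + loaded enzyme <-> second complex; second complex -> free enzyme + target; second substrate + target <-> idle adduct; 2 first complex <-> resting dimer; 2 starting material -> self-condensation product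
- the feed brings no volume worth counting
- the earlier runs were made in a closed, stirred flask

1. the set-up with the highest amount of target at the outlet or at the end, in percent of the starting material put in ("none" if the first two lie within 2 percentage points) (theta / epsilon / gamma / eta / none)
2. amount of target at the outlet or at the end, in percent of the starting material put in, theta
3. amount of target at the outlet or at the end, in percent of the starting material put in, epsilon
4. amount of target at the outlet or at the end, in percent of the starting material put in, gamma
5. amount of target at the outlet or at the end, in percent of the starting material put in, eta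

Ada multiplies each run's last reading by its charge and divides by its time. That gives 1.67 × 10⁻⁴ M s⁻¹ on Tuesday, 1.48 × 10⁻⁴ M s⁻¹ on Sunday and 1.39 × 10⁻⁴ M s⁻¹ on Friday, each carrying the scatter of one reading, 0.5 percentage points. Friday's charge is half of Tuesday's, yet its rate is 0.832 of Tuesday's, so she calls the law zero order in [starting material]. She carries the mean, 1.51 × 10⁻⁴ M s⁻¹, as the plateau rate: the molar rate of target while the enzyme stays full, whatever [starting material] stands. Her rule is that percent target equals plateau rate times time in the vessel, divided by the charge. This gives 9.07 % for eta, gamma and theta alike, and 27.2 % for epsilon.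

Bea holds to first order in [starting material], with Tuesday's constant 0.0500 min⁻¹. Ada objects that Friday's gives 0.0833 min⁻¹. In theta the feed holds the mean [starting material] at 0.120 M, so Bea expects 6.00 % there, and 23.1 % from the epsilon tank.

The forecast takes Ada's side but marks theta down, saying “early low starting material costs a little”. It gives 8.5 % for theta (6.8 % to 9.8 %), 25 % for epsilon (18 % to 29 %), 9.3 % for gamma (8 % to 10.5 %) and 9.5 % for eta (8.7 % to 10.3 %), with epsilon best.

The flasks give 8.13 % for theta, 25.8 % for epsilon, 8.75 % for gamma and 8.78 % for eta, so epsilon is best.

    starting material + free enzyme ⇌ first complex (K = 15.0 M⁻¹, k = 5300 M⁻¹ s⁻¹)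
    first complex ⇌ loaded enzyme + first product (K = 0.570 M, k = 25.0 s⁻¹)
    second substrate + loaded enzyme ⇌ second complex (K = 19.0 M⁻¹, k = 6100 M⁻¹ s⁻¹)
    second complex → free enzyme + target (k = 29.0 s⁻¹)
    second substrate + target ⇌ idle adduct, settled at all times (K = 1.00 M⁻¹)
    2 first complex ⇌ resting dimer, settled at all times (K = 3.80 × 10⁵ M⁻¹)
    2 starting material → self-condensation product (k = 1.90 × 10⁻⁵ M⁻¹ s⁻¹)

Theta's 8.13 % stands above Bea's 6.00 %, so the plateau holds, and the neighbour of theta charged with 0.80 M gives 2.19 % against the rule's 2.27 %. Eta has not come to rest: at 2.00 min, 91 % of its starting material stands free, with 65.1 % of the catalyst as resting dimer, the resting state. At 20.0 min eta holds 82.5 % target against the rule's 90.7 %, the rate over that stretch having been 1.37 × 10⁻⁴ M s⁻¹. Bea's first order is not reached even in that tail: from 2.00 min to 20.0 min eta's starting material falls from 91.1 % to 17.1 % of its charge, while second complex goes from 12.6 % to 10.2 % of the catalyst.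

The numbers in the tables are simulated with constants of no real substance; scatter was added.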